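**Numbering.** Atom numbers follow the cembrane skeleton: C1 (ring CH carrying C15), C2 (lactone O–CH), C3=C4 (methyl on C4), C5, C6=C7, C8 (methyl, OH), C9, C10, C11–C12 oxirane (methyl on C12), C13 (OAc), C14, C15=C17H2, C16 (lactone C=O). Compound numbers are those of the steps and of the list after step 21.

**Assumption.** (S)-Linalool 1 is taken as enantiomerically pure; any residual enantiomer would show up as a separable diastereomer after step 5.

## Analysis of the target

Target 38 is a cembranolide: a 14-membered carbocycle C1–C14 that is cis-fused across C1–C2 (H1 and H2 on the same face) to an α-methylene-γ-butyrolactone (ring atoms O, C2, C1, C15, C16, with exocyclic C15=C17). The macrocycle holds an E trisubstituted C3=C4 alkene and an E disubstituted C6=C7 alkene, skipped across the doubly allylic C5. It also holds a tertiary carbinol at C8, a trisubstituted C11–C12 oxirane and a secondary acetate at C13. The six stereocentres (1S, 2S, 8S, 11S, 12S, 13R) fall into three groups that do not relay to one another: the C1/C2 pair, the isolated C8, and the contiguous triad C11–C12–C13. In the oxirane, C10 and C13 lie on the same side (H11 and the C12 methyl are cis), so it is the epoxide of a Z-configured C11=C12 olefin and cannot come from the usual E olefin. The C13 oxygen sits on the side that a hydroxyl-directed epoxidation of the Z allylic C13 alcohol would not deliver, because allylic 1,3-strain steers such an epoxidation to the other diastereomer. Sensitive groups are the Michael-accepting methylene lactone, the oxirane with the C8 hydroxyl four atoms away (acid-promoted tetrahydrofuran formation), the doubly allylic C5 and the acetate. The difficulty is to close a 14-membered ring with two defined alkene geometries while giving each stereo-group its own control element. The strategy rests on the C2 carbinol bonded to the E C3=C4(CH3) alkene, which is the retron of a coupling of an aldehyde, a terminal alkyne and a methyl donor.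

## Retrosynthetic reasoning

**C15=C17 and C13 acetate (38 back to 32).** The methylene group is unmasked last, by methylation and elimination of the amine 36, so that the Michael acceptor never meets fluoride, free alkoxides or a metathesis catalyst. Amine 36 comes from the diol 35 by acetylation of the secondary C13 hydroxyl; the tertiary C8 hydroxyl is inert to it. Diol 35 comes from 34 by loss of both silyl groups, and 34 from the macrocyclic lactone 32 by a Mannich reaction at C15, the only enolisable position.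

**C6=C7 (32 back to 31).** The ring is opened at the one simple disubstituted alkene. Ring-closing metathesis of the two monosubstituted alkenes of 31 should give the E olefin, and both termini already exist in the building blocks 26 and 1. Cutting here leaves every stereocentre outside the ring-forming event. The lactone is closed first because the cis-fused five-membered ring holds C3 and C14 on one face and pre-folds the chain.

**Lactone C–O bond (31 back to 29).** The C2 hydroxyl of 29 closes onto the C16 tert-butyl ester. The C2–O bond is never broken, so the lactone inherits the C2 configuration.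

**C2–C3 and C4–CH3 (29 back to 25, 26 and 27; key disconnection).** Cutting both bonds at once removes the trisubstituted alkene and the carbinol in one operation. It splits the molecule into the stereochemically dense aldehyde 25 and the five-carbon enyne 26, with 27 as the methyl source. The forward reaction must place the aldehyde carbon on the unsubstituted alkyne carbon, add the methyl group cis to it, and leave the two terminal alkenes untouched. The C2 configuration is the one element it cannot be relied on to fix.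

**C1–C15 and the C2 aldehyde (25 back to 20 and 21).** The branched C1 centre is set by auxiliary-controlled alkylation of the imide 20 with 21, the oxazolidinone 18 shielding one enolate face. Reduction of 23 to the alcohol 24 and re-oxidation give the aldehyde without touching the tert-butyl ester. An acetic ester rather than a methylene lactone is carried so that nothing in 25 competes in the nickel step or in the metathesis.

**C2 carboxyl (20 back to 13).** The acid 17 derives from the terminal alkene of 13 by anti-Markovnikov hydration and oxidation. The allyl group is thus a three-carbon homoenolate equivalent for C14–C1–C2.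

**C13–C14 (13 back to 10).** The C13 carbinol is made by reagent-controlled allylation of the epoxy aldehyde 10 and is then silylated. The oxirane is installed before C13 because the required C12/C13 relationship is the one favoured by addition to an α,β-epoxy aldehyde, not the one a directed epoxidation of the Z allylic C13 alcohol would give. Aldehyde 10 cannot epimerise, since C12 is quaternary.

**Oxirane (10 back to 8).** Epoxy alcohol 9 comes from the primary Z allylic alcohol 8 by a catalyst-controlled asymmetric epoxidation. The chiral catalyst sets C11 and C12 together; C8 is too remote to help or hinder.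

**C11=C12 (8 back to 4 and 5).** The Z trisubstituted olefin is built by a Z-selective phosphonate olefination of aldehyde 4 with 5, followed by reduction of the ester 7. An allylic oxidation of the E methyl group of 2 would be shorter, but it places C13 trans to C10 and leads to the wrong oxirane, so the prenyl terminus is cut off and rebuilt.

**C8 (4 back to 1).** Aldehyde 4 is the ozonolysis product of the silyl ether 2 of (S)-linalool 1, which supplies C7–C11 and the C8 stereocentre from the chiral pool. Both hydroxyls are carried as triethylsilyl ethers so that one mild fluoride treatment frees them together near the end.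

## Alternatives that were turned down

**Alternative 1:** Wittig ring contraction, disconnecting C1–C2. The 17-membered cyclic allyl propargyl ether A1 (oxygen bridging C2 and C17) would be lithiated at propargylic C2 with an alkyllithium base. The [2,3]-shift then forms C1–C2, cleaves O–C17 and contracts the ring to the 14-membered cycloalkynol A2.
- For: one step gives the carbocycle and both C1 and C2, and it leaves the C15=C17 methylene already in place, which is better than the two-step methylenation used here. A 17-membered ether is also easier to close than a 14-membered carbocycle.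
- Against: A2 has a C3≡C4 alkyne without the C4 methyl, so the E trisubstituted alkene needs a later hydrometalation and methylation on the macrocycle. The C1/C2 configuration depends on the folding of a large ring and on the geometry of the C1=C15 olefin, and its absolute sense must be relayed from remote C8 and C13. C5 is both propargylic and allylic and competes with C2 for the base. As drawn, A2 carries the E C11=C12 olefin, whose epoxidation puts C10 and C13 trans, not cis as in 38.
- Comparison: three different silyl groups and a long finish (alkyne to alkene, lactone oxidation, epoxidation, acetylation) make it longer than the chosen route, which sets C1 with an auxiliary and the C3=C4 geometry in the bond-forming step.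

**Alternative 2:** allyl–alkenyl Stille macrocyclisation, disconnecting C5–C6. A zerovalent palladium catalyst with a weakly donating arsine ligand would ionise the C5 allylic chloride of the seco compound A3 and couple it with the E C6 alkenylstannane, giving the carbocycle A4 with the skipped diene in place.
- For: this is the strongest alternative on late-stage economy. All six stereocentres, the oxirane and the acetate are set before the ring closes, the C6=C7 geometry is fixed by the stannane and not by metathesis thermodynamics, and only desilylation and allylic oxidation to the lactone remain. On these points it is better than the chosen route.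
- Against: the π-allyl intermediate can scramble the C3=C4 geometry through syn/anti isomerisation and can couple at C3 instead of C5. A3 needs a labile allylic chloride and an alkenylstannane next to a free tertiary carbinol, both installed late on a fully functionalised, oxirane-bearing chain. The linear sequence to A3 is long and leaves tin waste.
- Comparison: the chosen route builds C3–C6 and the methyl group from 26 and 27 in one step and fixes C3=C4 by syn carbometalation, at the price of uncertain C2 control and a metathesis ring closure.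

**Alternative 3:** nickel reductive ynal macrocyclisation, disconnecting C12–C13. Zerovalent nickel with an N-heterocyclic carbene and a trialkylsilane would join the C13 aldehyde of the ynal A5 to C12 of its C11≡C12–CH3 alkyne, closing the ring to the silyl-protected allylic alcohol A6.
- For: macrocyclisations of this type are better precedented than metathesis onto a vinyl group next to a quaternary carbinol, and ring and carbinol form together.
- Against, decisively: hydrogen and C13 add cis across the alkyne, so C10 and C13 end up trans (the E olefin). Its epoxide is the wrong geometric series for 38, and the mechanism cannot give the Z isomer. C13 would also depend on macrocyclic control, and the C1/C2 region would still have to be made beforehand.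
- Comparison: the chosen route uses the same nickel manifold at C2–C3, where cis addition (methyl cis to C2) is exactly the geometry 38 needs.

Key step: step 15

## Steps

Step 1
Reactants: 1 (S)-linalool
Product: 2 (3S)-3,7-dimethyl-3-(triethylsilyloxy)octa-1,6-diene
Conditions: TESOTf, 2,6-lutidine, CH2Cl2, −78 → 0 °C
Reagents that add atoms: triethylsilyl trifluoromethanesulfonate, CC[Si](CC)(CC)OS(=O)(=O)C(F)(F)F
Why: Silyl triflate with a hindered pyridine base silylates tertiary alcohols (silyl ether formation); the C8 stereocentre is not involved.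

Step 2
Reactants: 2 (3S)-3,7-dimethyl-3-(triethylsilyloxy)octa-1,6-diene
Product: 4 (4S)-4-methyl-4-(triethylsilyloxy)hex-5-enal, via ozonide 3 (not isolated)
Conditions: O3 (1 equiv, Sudan Red 7B end point), CH2Cl2, −78 °C; then Me2S, −78 °C → rt
Reagents that add atoms: ozone, [O-][O+]=O
Why: Ozonolysis (Criegee mechanism) is fastest at the electron-rich trisubstituted alkene; the monosubstituted vinyl group on the oxygenated quaternary carbon should be left when ozone is limited to one equivalent, and reductive work-up of 3 gives the aldehyde.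

Step 3
Reactants: 4 (4S)-4-methyl-4-(triethylsilyloxy)hex-5-enal; 5 ethyl 2-[bis(2,2,2-trifluoroethoxy)phosphoryl]propanoate
Product: 7 ethyl (2Z,6S)-2,6-dimethyl-6-(triethylsilyloxy)octa-2,7-dienoate, via phosphonate anion 6 (not isolated)
Conditions: KN(SiMe3)2, 18-crown-6, THF, −78 °C
Reagents that add atoms: none
Why: Still–Gennari olefination: the electron-poor phosphonate with a dissociated potassium counter-ion eliminates fast from the kinetic adduct and should give the Z enoate, which places C13 cis to C10 as the oxirane of 38 requires.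

Step 4
Reactants: 7 ethyl (2Z,6S)-2,6-dimethyl-6-(triethylsilyloxy)octa-2,7-dienoate
Product: 8 (2Z,6S)-2,6-dimethyl-6-(triethylsilyloxy)octa-2,7-dien-1-ol
Conditions: iBu2AlH, CH2Cl2, −78 °C; aq. potassium sodium tartrate
Reagents that add atoms: none
Why: 1,2-Reduction of the enoate by the aluminium hydride gives the allylic alcohol; the Z geometry is not touched.

Step 5
Reactants: 8 (2Z,6S)-2,6-dimethyl-6-(triethylsilyloxy)octa-2,7-dien-1-ol
Product: 9 [(2R,3S)-2-methyl-3-[(3S)-3-methyl-3-(triethylsilyloxy)pent-4-en-1-yl]oxiran-2-yl]methanol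
Conditions: Ti(OiPr)4 (20 mol %), D-(−)-diisopropyl tartrate (24 mol %), t-BuOOH, 4 Å molecular sieves, CH2Cl2, −20 °C
Reagents that add atoms: tert-butyl hydroperoxide, CC(C)(C)OO
Why: Sharpless asymmetric epoxidation: the titanium tartrate complex binds the allylic hydroxyl and the D-(−)-tartrate delivers oxygen to the face that sets C11 and C12 (catalyst control, opposite in sense to the L-(+)-tartrate that gives 2S epoxy alcohols); syn addition keeps C10 and C13 cis, and the isolated vinyl group is not an allylic alcohol and should not react.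

Step 6
Reactants: 9 [(2R,3S)-2-methyl-3-[(3S)-3-methyl-3-(triethylsilyloxy)pent-4-en-1-yl]oxiran-2-yl]methanol
Product: 10 (2S,3S)-2-methyl-3-[(3S)-3-methyl-3-(triethylsilyloxy)pent-4-en-1-yl]oxirane-2-carbaldehyde
Conditions: Dess–Martin periodinane, NaHCO3, CH2Cl2, 0 °C → rt
Reagents that add atoms: none
Why: Buffered Dess–Martin oxidation of the primary alcohol; the α-carbon C12 is quaternary, so the epoxy aldehyde cannot epimerise.

Step 7
Reactants: 10 (2S,3S)-2-methyl-3-[(3S)-3-methyl-3-(triethylsilyloxy)pent-4-en-1-yl]oxirane-2-carbaldehyde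
Product: 12 (1R)-1-[(2R,3S)-2-methyl-3-[(3S)-3-methyl-3-(triethylsilyloxy)pent-4-en-1-yl]oxiran-2-yl]but-3-en-1-ol, via borinate 11 (not isolated)
Conditions: (+)-Ipc2B(allyl), Et2O, −78 °C; then aq. NaHCO3, H2O2, 0 °C → rt
Reagents that add atoms: (+)-B-allyldiisopinocampheylborane (from (−)-α-pinene), C=CCB([C@H]1C[C@H]2C[C@@H]([C@@H]1C)C2(C)C)[C@H]1C[C@H]2C[C@@H]([C@@H]1C)C2(C)C
Why: Brown allylboration through a chair transition state; the (−)-α-pinene-derived reagent adds in the sense that turns benzaldehyde into (R)-1-phenylbut-3-en-1-ol and should set C13 as R. The polar Felkin–Anh preference of the epoxy aldehyde (attack anti to the oxirane C–O bond, past the methyl group) points the same way.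

Step 8
Reactants: 12 (1R)-1-[(2R,3S)-2-methyl-3-[(3S)-3-methyl-3-(triethylsilyloxy)pent-4-en-1-yl]oxiran-2-yl]but-3-en-1-ol
Product: 13 triethyl{[(1R)-1-[(2S,3S)-2-methyl-3-[(3S)-3-methyl-3-(triethylsilyloxy)pent-4-en-1-yl]oxiran-2-yl]but-3-en-1-yl]oxy}silane
Conditions: TESCl, imidazole, DMAP (cat.), DMF, rt
Reagents that add atoms: chlorotriethylsilane, CC[Si](CC)(CC)Cl
Why: Silylation of the secondary C13 alcohol with chlorosilane and imidazole; these conditions are not Lewis acidic and should spare the oxirane.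

Step 9
Reactants: 13 triethyl{[(1R)-1-[(2S,3S)-2-methyl-3-[(3S)-3-methyl-3-(triethylsilyloxy)pent-4-en-1-yl]oxiran-2-yl]but-3-en-1-yl]oxy}silane
Product: 15 (4R)-4-[(2S,3S)-2-methyl-3-[(3S)-3-methyl-3-(triethylsilyloxy)pent-4-en-1-yl]oxiran-2-yl]-4-(triethylsilyloxy)butan-1-ol, via alkylborane 14 (not isolated)
Conditions: Cy2BH (from cyclohexene, BH3·SMe2), THF, 0 °C; then NaOH, H2O2, 0 °C → rt
Reagents that add atoms: hydrogen peroxide, OO
Why: Anti-Markovnikov hydroboration–oxidation; the bulky dialkylborane should pick the unhindered C1=C2 alkene over the vinyl group on the quaternary, oxygen-bearing C8.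

Step 10
Reactants: 15 (4R)-4-[(2S,3S)-2-methyl-3-[(3S)-3-methyl-3-(triethylsilyloxy)pent-4-en-1-yl]oxiran-2-yl]-4-(triethylsilyloxy)butan-1-ol
Product: 17 (4R)-4-[(2S,3S)-2-methyl-3-[(3S)-3-methyl-3-(triethylsilyloxy)pent-4-en-1-yl]oxiran-2-yl]-4-(triethylsilyloxy)butanoic acid, via aldehyde 16 (not isolated)
Conditions: TEMPO (cat.), PhI(OAc)2, MeCN/pH 7 phosphate buffer, rt
Reagents that add atoms: water, O
Why: Oxoammonium-mediated oxidation of the primary alcohol through the aldehyde hydrate to the acid; the buffered medium should tolerate the silyl ethers, the oxirane and the vinyl group.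

Step 11
Reactants: 17 (4R)-4-[(2S,3S)-2-methyl-3-[(3S)-3-methyl-3-(triethylsilyloxy)pent-4-en-1-yl]oxiran-2-yl]-4-(triethylsilyloxy)butanoic acid; 18 (4R)-4-benzyl-1,3-oxazolidin-2-one
Product: 20 (4R)-4-benzyl-3-[(4R)-4-[(2S,3S)-2-methyl-3-[(3S)-3-methyl-3-(triethylsilyloxy)pent-4-en-1-yl]oxiran-2-yl]-4-(triethylsilyloxy)butanoyl]-1,3-oxazolidin-2-one, via mixed anhydride 19 (not isolated)
Conditions: PivCl, Et3N, THF, −20 °C; then 18, LiCl, −20 °C → rt
Reagents that add atoms: none
Why: N-Acylation of the oxazolidinone through the mixed pivalic anhydride, which is attacked at its less hindered carbonyl.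

Step 12
Reactants: 20 (4R)-4-benzyl-3-[(4R)-4-[(2S,3S)-2-methyl-3-[(3S)-3-methyl-3-(triethylsilyloxy)pent-4-en-1-yl]oxiran-2-yl]-4-(triethylsilyloxy)butanoyl]-1,3-oxazolidin-2-one; 21 tert-butyl bromoacetate
Product: 23 tert-butyl (3S,5R)-3-[(4R)-4-benzyl-2-oxo-1,3-oxazolidine-3-carbonyl]-5-[(2S,3S)-2-methyl-3-[(3S)-3-methyl-3-(triethylsilyloxy)pent-4-en-1-yl]oxiran-2-yl]-5-(triethylsilyloxy)pentanoate, via sodium enolate 22 (not isolated)
Conditions: NaN(SiMe3)2, THF, −78 °C; then 21, −78 → −40 °C
Reagents that add atoms: none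
Why: Evans asymmetric alkylation: the chelated Z enolate is shielded on one face by the benzyl group of the (R)-auxiliary, so the bromoacetate should enter from the other face and set C1 as S.

Step 13
Reactants: 23 tert-butyl (3S,5R)-3-[(4R)-4-benzyl-2-oxo-1,3-oxazolidine-3-carbonyl]-5-[(2S,3S)-2-methyl-3-[(3S)-3-methyl-3-(triethylsilyloxy)pent-4-en-1-yl]oxiran-2-yl]-5-(triethylsilyloxy)pentanoate
Product: 24 tert-butyl (3S,5R)-3-(hydroxymethyl)-5-[(2S,3S)-2-methyl-3-[(3S)-3-methyl-3-(triethylsilyloxy)pent-4-en-1-yl]oxiran-2-yl]-5-(triethylsilyloxy)pentanoate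
Conditions: LiBH4, MeOH (1 equiv), THF, 0 °C
Reagents that add atoms: none
Why: Reductive cleavage of the imide at its exocyclic carbonyl by the borohydride; the tert-butyl ester and the hindered oxirane should survive at 0 °C, and the auxiliary is recovered.

Step 14
Reactants: 24 tert-butyl (3S,5R)-3-(hydroxymethyl)-5-[(2S,3S)-2-methyl-3-[(3S)-3-methyl-3-(triethylsilyloxy)pent-4-en-1-yl]oxiran-2-yl]-5-(triethylsilyloxy)pentanoate
Product: 25 tert-butyl (3S,5R)-3-formyl-5-[(2S,3S)-2-methyl-3-[(3S)-3-methyl-3-(triethylsilyloxy)pent-4-en-1-yl]oxiran-2-yl]-5-(triethylsilyloxy)pentanoate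
Conditions: Dess–Martin periodinane, NaHCO3, CH2Cl2, 0 °C
Reagents that add atoms: none
Why: Buffered Dess–Martin oxidation is non-basic and should not epimerise the α-stereocentre C1; the aldehyde is used at once.

Step 15
Reactants: 25 tert-butyl (3S,5R)-3-formyl-5-[(2S,3S)-2-methyl-3-[(3S)-3-methyl-3-(triethylsilyloxy)pent-4-en-1-yl]oxiran-2-yl]-5-(triethylsilyloxy)pentanoate; 26 pent-1-en-4-yne; 27 dimethylzinc
Product: 29 tert-butyl (3S,4R,5E)-4-hydroxy-6-methyl-3-[(2R)-2-[(2S,3S)-2-methyl-3-[(3S)-3-methyl-3-(triethylsilyloxy)pent-4-en-1-yl]oxiran-2-yl]-2-(triethylsilyloxy)ethyl]nona-5,8-dienoate, via methylzinc alkoxide 28 (not isolated)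
Conditions: Ni(cod)2 (10–20 mol %), ZnMe2 (2.5 equiv), THF, 0 °C, 25 and 26 added together by syringe pump; aq. NH4Cl
Reagents that add atoms: none
Why: Zerovalent nickel binds the alkyne of 26 and the aldehyde of 25 (activated by the Lewis-acidic zinc reagent) and couples them oxidatively to a five-membered oxanickelacycle with C2 bonded to the unsubstituted alkyne carbon C3 and nickel on C4; a methyl group then passes from 27 to nickel as zinc takes the oxygen, and reductive elimination forms C4–CH3 with retention, so C2 and the methyl group end up cis and C3=C4 is E. The closest known reaction type is the nickel-catalysed three-component alkylative coupling of aldehydes, terminal alkynes and diorganozincs, run without phosphine and with a zinc reagent that has no β-hydrogen, so that methyl transfer ends the cycle. No ring is closed. Regioselectivity comes from the terminal alkyne, whose substituent sits next to nickel in the metallacycle, and the alkene geometry from the syn carbometalation. The one new stereocentre, C2, is controlled only by 1,2-induction from C1 (Felkin–Anh); both α-substituents at C1 are methylene groups, so the bias should be small and may even favour the C2 epimer, the epimers should be separable here or as lactones, and the unwanted one is converged as described under the risks. Chemoselectivity rests on the inertness of the two monosubstituted alkenes, the oxirane, the silyl ethers and the tert-butyl ester toward zerovalent nickel and 27, and on slow addition to hold back alkyne oligomerisation and direct methyl addition to the aldehyde.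

Step 16
Reactants: 29 tert-butyl (3S,4R,5E)-4-hydroxy-6-methyl-3-[(2R)-2-[(2S,3S)-2-methyl-3-[(3S)-3-methyl-3-(triethylsilyloxy)pent-4-en-1-yl]oxiran-2-yl]-2-(triethylsilyloxy)ethyl]nona-5,8-dienoate
Product: 31 (4S,5R)-5-[(1E)-2-methylpenta-1,4-dien-1-yl]-4-[(2R)-2-[(2S,3S)-2-methyl-3-[(3S)-3-methyl-3-(triethylsilyloxy)pent-4-en-1-yl]oxiran-2-yl]-2-(triethylsilyloxy)ethyl]oxolan-2-one, via potassium alkoxide 30 (not isolated)
Conditions: KN(SiMe3)2 (1.05 equiv), THF, −78 → 0 °C; aq. NH4Cl
Reagents that add atoms: none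
Why: The C2 alkoxide attacks the tert-butyl ester in a 5-exo-trig lactonisation and expels tert-butoxide; the C2–O bond is not broken, so the cis relation of C3 and C14 follows from the centres already set.

Step 17
Reactants: 31 (4S,5R)-5-[(1E)-2-methylpenta-1,4-dien-1-yl]-4-[(2R)-2-[(2S,3S)-2-methyl-3-[(3S)-3-methyl-3-(triethylsilyloxy)pent-4-en-1-yl]oxiran-2-yl]-2-(triethylsilyloxy)ethyl]oxolan-2-one
Product: 32 (1S,2R,3E,6E,8S,11S,12S,13R)-11,12-epoxy-8,13-bis(triethylsilyloxy)-17-norcembra-3,6-dien-16,2-olide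
Conditions: second-generation Grubbs catalyst (10 mol %), 1,4-benzoquinone (20 mol %), toluene (1 mM), 80 °C
Reagents that add atoms: none
Why: Ring-closing metathesis: the carbene loads at the unhindered C6 terminus and closes onto the C7 vinyl group, the E olefin being expected under the thermodynamic control of this catalyst next to the quaternary C8. The trisubstituted C3=C4 alkene should stay out, and benzoquinone is added against isomerisation of the skipped diene.

Step 18
Reactants: 32 (1S,2R,3E,6E,8S,11S,12S,13R)-11,12-epoxy-8,13-bis(triethylsilyloxy)-17-norcembra-3,6-dien-16,2-olide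
Product: 34 (1S,2R,3E,6E,8S,11S,12S,13R,15R)-17-(dimethylamino)-11,12-epoxy-8,13-bis(triethylsilyloxy)cembra-3,6-dien-16,2-olide, via lithium enolate 33 (not isolated)
Conditions: LiN(iPr)2, THF, −78 °C; then Me2N=CH2 I (Eschenmoser's salt), −78 → 0 °C
Reagents that add atoms: N,N-dimethylmethyleneiminium iodide, C=[N+](C)C.[I-]
Why: Mannich reaction of the lactone enolate; C15 is the only enolisable position and the aminomethyl group should enter trans to C14, a configuration that is erased in step 21.

Step 19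
Reactants: 34 (1S,2R,3E,6E,8S,11S,12S,13R,15R)-17-(dimethylamino)-11,12-epoxy-8,13-bis(triethylsilyloxy)cembra-3,6-dien-16,2-olide
Product: 35 (1S,2R,3E,6E,8S,11S,12R,13R,15R)-17-(dimethylamino)-11,12-epoxy-8,13-dihydroxycembra-3,6-dien-16,2-olide
Conditions: Bu4NF, AcOH (1:1), THF, 0 °C → rt
Reagents that add atoms: none
Why: Fluoride cleaves both triethylsilyl ethers; the acetic acid buffer avoids free alkoxides next to the oxirane, and no Michael acceptor is present yet.

Step 20
Reactants: 35 (1S,2R,3E,6E,8S,11S,12R,13R,15R)-17-(dimethylamino)-11,12-epoxy-8,13-dihydroxycembra-3,6-dien-16,2-olide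
Product: 36 (1S,2R,3E,6E,8S,11S,12S,13R,15R)-13-acetoxy-17-(dimethylamino)-11,12-epoxy-8-hydroxycembra-3,6-dien-16,2-olide
Conditions: Ac2O, pyridine, DMAP (cat.), CH2Cl2, 0 °C → rt
Reagents that add atoms: acetic anhydride, CC(=O)OC(C)=O
Why: Acylation of the secondary C13 alcohol; the tertiary C8 alcohol should not be acetylated under these conditions.

Step 21
Reactants: 36 (1S,2R,3E,6E,8S,11S,12S,13R,15R)-13-acetoxy-17-(dimethylamino)-11,12-epoxy-8-hydroxycembra-3,6-dien-16,2-olide
Product: 38 (1S,2S,3E,6E,8S,11S,12S,13R)-13-acetoxy-11,12-epoxy-8-hydroxycembra-3,6,15(17)-trien-16,2-olide, via ammonium iodide 37 (not isolated)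
Conditions: MeI, CH2Cl2/MeOH, rt; then aq. NaHCO3, CH2Cl2, rt
Reagents that add atoms: none
Why: Exhaustive N-methylation and Hofmann-type β-elimination through the lactone enolate (E1cB) unveil the exocyclic methylene under mild base, so the Michael acceptor appears only in the last step.

## Compound list

1 | (S)-linalool, (3S)-3,7-dimethylocta-1,6-dien-3-ol | C=C[C@@](C)(O)CCC=C(C)C | starting material
2 | (3S)-3,7-dimethyl-3-(triethylsilyloxy)octa-1,6-diene | C=C[C@@](C)(O[Si](CC)(CC)CC)CCC=C(C)C | intermediate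
3 | 3,3-dimethyl-5-[(3S)-3-methyl-3-(triethylsilyloxy)pent-4-en-1-yl]-1,2,4-trioxolane (ozonide, both epimers at the ring CH) | C=C[C@@](C)(O[Si](CC)(CC)CC)CCC1OOC(C)(C)O1 | intermediate
4 | (4S)-4-methyl-4-(triethylsilyloxy)hex-5-enal | C=C[C@@](C)(O[Si](CC)(CC)CC)CCC=O | intermediate
5 | ethyl 2-[bis(2,2,2-trifluoroethoxy)phosphoryl]propanoate | CCOC(=O)C(C)P(=O)(OCC(F)(F)F)OCC(F)(F)F | starting material
6 | potassium salt of the α-carbanion of 5 | [K+].CCOC(=O)[C-](C)P(=O)(OCC(F)(F)F)OCC(F)(F)F | intermediate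
7 | ethyl (2Z,6S)-2,6-dimethyl-6-(triethylsilyloxy)octa-2,7-dienoate | CCOC(=O)/C(C)=C\CC[C@](C)(O[Si](CC)(CC)CC)C=C | intermediate
8 | (2Z,6S)-2,6-dimethyl-6-(triethylsilyloxy)octa-2,7-dien-1-ol | OC/C(C)=C\CC[C@](C)(O[Si](CC)(CC)CC)C=C | intermediate
9 | [(2R,3S)-2-methyl-3-[(3S)-3-methyl-3-(triethylsilyloxy)pent-4-en-1-yl]oxiran-2-yl]methanol | OC[C@@]1(C)O[C@H]1CC[C@](C)(O[Si](CC)(CC)CC)C=C | intermediate
10 | (2S,3S)-2-methyl-3-[(3S)-3-methyl-3-(triethylsilyloxy)pent-4-en-1-yl]oxirane-2-carbaldehyde | O=C[C@@]1(C)O[C@H]1CC[C@](C)(O[Si](CC)(CC)CC)C=C | intermediate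
11 | O-diisopinocampheylboryl derivative (borinate) of 12 | C=CC[C@@H](OB([C@H]1C[C@H]2C[C@@H]([C@@H]1C)C2(C)C)[C@H]1C[C@H]2C[C@@H]([C@@H]1C)C2(C)C)[C@@]1(C)O[C@H]1CC[C@](C)(O[Si](CC)(CC)CC)C=C | intermediate
12 | (1R)-1-[(2R,3S)-2-methyl-3-[(3S)-3-methyl-3-(triethylsilyloxy)pent-4-en-1-yl]oxiran-2-yl]but-3-en-1-ol | C=CC[C@@H](O)[C@@]1(C)O[C@H]1CC[C@](C)(O[Si](CC)(CC)CC)C=C | intermediate
13 | triethyl{[(1R)-1-[(2S,3S)-2-methyl-3-[(3S)-3-methyl-3-(triethylsilyloxy)pent-4-en-1-yl]oxiran-2-yl]but-3-en-1-yl]oxy}silane | C=CC[C@@H](O[Si](CC)(CC)CC)[C@@]1(C)O[C@H]1CC[C@](C)(O[Si](CC)(CC)CC)C=C | intermediate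
14 | B-alkyldicyclohexylborane from 13 (boron on C2) | C1CCCCC1B(CCC[C@@H](O[Si](CC)(CC)CC)[C@@]2(C)O[C@H]2CC[C@](C)(O[Si](CC)(CC)CC)C=C)C1CCCCC1 | intermediate
15 | (4R)-4-[(2S,3S)-2-methyl-3-[(3S)-3-methyl-3-(triethylsilyloxy)pent-4-en-1-yl]oxiran-2-yl]-4-(triethylsilyloxy)butan-1-ol | OCCC[C@@H](O[Si](CC)(CC)CC)[C@@]1(C)O[C@H]1CC[C@](C)(O[Si](CC)(CC)CC)C=C | intermediate
16 | (4R)-4-[(2S,3S)-2-methyl-3-[(3S)-3-methyl-3-(triethylsilyloxy)pent-4-en-1-yl]oxiran-2-yl]-4-(triethylsilyloxy)butanal | O=CCC[C@@H](O[Si](CC)(CC)CC)[C@@]1(C)O[C@H]1CC[C@](C)(O[Si](CC)(CC)CC)C=C | intermediate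
17 | (4R)-4-[(2S,3S)-2-methyl-3-[(3S)-3-methyl-3-(triethylsilyloxy)pent-4-en-1-yl]oxiran-2-yl]-4-(triethylsilyloxy)butanoic acid | OC(=O)CC[C@@H](O[Si](CC)(CC)CC)[C@@]1(C)O[C@H]1CC[C@](C)(O[Si](CC)(CC)CC)C=C | intermediate
18 | (4R)-4-benzyl-1,3-oxazolidin-2-one | O=C1N[C@H](Cc2ccccc2)CO1 | starting material
19 | mixed anhydride of 17 with pivalic acid | CC(C)(C)C(=O)OC(=O)CC[C@@H](O[Si](CC)(CC)CC)[C@@]1(C)O[C@H]1CC[C@](C)(O[Si](CC)(CC)CC)C=C | intermediate
20 | (4R)-4-benzyl-3-[(4R)-4-[(2S,3S)-2-methyl-3-[(3S)-3-methyl-3-(triethylsilyloxy)pent-4-en-1-yl]oxiran-2-yl]-4-(triethylsilyloxy)butanoyl]-1,3-oxazolidin-2-one | O=C(CC[C@@H](O[Si](CC)(CC)CC)[C@@]1(C)O[C@H]1CC[C@](C)(O[Si](CC)(CC)CC)C=C)N1[C@H](Cc2ccccc2)COC1=O | intermediate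
21 | tert-butyl bromoacetate | BrCC(=O)OC(C)(C)C | starting material
22 | sodium (Z)-enolate of 20 | [Na+].[O-]/C(=C\C[C@@H](O[Si](CC)(CC)CC)[C@@]1(C)O[C@H]1CC[C@](C)(O[Si](CC)(CC)CC)C=C)N1[C@H](Cc2ccccc2)COC1=O | intermediate
23 | tert-butyl (3S,5R)-3-[(4R)-4-benzyl-2-oxo-1,3-oxazolidine-3-carbonyl]-5-[(2S,3S)-2-methyl-3-[(3S)-3-methyl-3-(triethylsilyloxy)pent-4-en-1-yl]oxiran-2-yl]-5-(triethylsilyloxy)pentanoate | O=C([C@H](CC(=O)OC(C)(C)C)C[C@@H](O[Si](CC)(CC)CC)[C@@]1(C)O[C@H]1CC[C@](C)(O[Si](CC)(CC)CC)C=C)N1[C@H](Cc2ccccc2)COC1=O | intermediate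
24 | tert-butyl (3S,5R)-3-(hydroxymethyl)-5-[(2S,3S)-2-methyl-3-[(3S)-3-methyl-3-(triethylsilyloxy)pent-4-en-1-yl]oxiran-2-yl]-5-(triethylsilyloxy)pentanoate | OC[C@H](CC(=O)OC(C)(C)C)C[C@@H](O[Si](CC)(CC)CC)[C@@]1(C)O[C@H]1CC[C@](C)(O[Si](CC)(CC)CC)C=C | intermediate
25 | tert-butyl (3S,5R)-3-formyl-5-[(2S,3S)-2-methyl-3-[(3S)-3-methyl-3-(triethylsilyloxy)pent-4-en-1-yl]oxiran-2-yl]-5-(triethylsilyloxy)pentanoate | O=C[C@H](CC(=O)OC(C)(C)C)C[C@@H](O[Si](CC)(CC)CC)[C@@]1(C)O[C@H]1CC[C@](C)(O[Si](CC)(CC)CC)C=C | intermediate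
26 | pent-1-en-4-yne | C#CCC=C | starting material
27 | dimethylzinc | C[Zn]C | starting material
28 | methylzinc alkoxide of 29 | C=CC/C(C)=C/[C@H](O[Zn]C)[C@H](CC(=O)OC(C)(C)C)C[C@@H](O[Si](CC)(CC)CC)[C@@]1(C)O[C@H]1CC[C@](C)(O[Si](CC)(CC)CC)C=C | intermediate
29 | tert-butyl (3S,4R,5E)-4-hydroxy-6-methyl-3-[(2R)-2-[(2S,3S)-2-methyl-3-[(3S)-3-methyl-3-(triethylsilyloxy)pent-4-en-1-yl]oxiran-2-yl]-2-(triethylsilyloxy)ethyl]nona-5,8-dienoate | C=CC/C(C)=C/[C@H](O)[C@H](CC(=O)OC(C)(C)C)C[C@@H](O[Si](CC)(CC)CC)[C@@]1(C)O[C@H]1CC[C@](C)(O[Si](CC)(CC)CC)C=C | intermediate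
30 | potassium alkoxide of 29 | [K+].C=CC/C(C)=C/[C@H]([O-])[C@H](CC(=O)OC(C)(C)C)C[C@@H](O[Si](CC)(CC)CC)[C@@]1(C)O[C@H]1CC[C@](C)(O[Si](CC)(CC)CC)C=C | intermediate
31 | (4S,5R)-5-[(1E)-2-methylpenta-1,4-dien-1-yl]-4-[(2R)-2-[(2S,3S)-2-methyl-3-[(3S)-3-methyl-3-(triethylsilyloxy)pent-4-en-1-yl]oxiran-2-yl]-2-(triethylsilyloxy)ethyl]oxolan-2-one | C=CC/C(C)=C/[C@@H]1OC(=O)C[C@@H]1C[C@@H](O[Si](CC)(CC)CC)[C@@]1(C)O[C@H]1CC[C@](C)(O[Si](CC)(CC)CC)C=C | intermediate
32 | (1S,2R,3E,6E,8S,11S,12S,13R)-11,12-epoxy-8,13-bis(triethylsilyloxy)-17-norcembra-3,6-dien-16,2-olide | C1C(=O)O[C@H]2/C=C(\C)C/C=C/[C@@](C)(O[Si](CC)(CC)CC)CC[C@@H]3O[C@]3(C)[C@H](O[Si](CC)(CC)CC)C[C@@H]12 | intermediate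
33 | lithium enolate of 32 (C15=C16–O−) | C1=C([O-])O[C@H]2/C=C(\C)C/C=C/[C@@](C)(O[Si](CC)(CC)CC)CC[C@@H]3O[C@]3(C)[C@H](O[Si](CC)(CC)CC)C[C@@H]12.[Li+] | intermediate
34 | (1S,2R,3E,6E,8S,11S,12S,13R,15R)-17-(dimethylamino)-11,12-epoxy-8,13-bis(triethylsilyloxy)cembra-3,6-dien-16,2-olide | CN(C)C[C@@H]1C(=O)O[C@H]2/C=C(\C)C/C=C/[C@@](C)(O[Si](CC)(CC)CC)CC[C@@H]3O[C@]3(C)[C@H](O[Si](CC)(CC)CC)C[C@@H]12 | intermediate
35 | (1S,2R,3E,6E,8S,11S,12R,13R,15R)-17-(dimethylamino)-11,12-epoxy-8,13-dihydroxycembra-3,6-dien-16,2-olide | CN(C)C[C@@H]1C(=O)O[C@H]2/C=C(\C)C/C=C/[C@@](C)(O)CC[C@@H]3O[C@]3(C)[C@H](O)C[C@@H]12 | intermediate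
36 | (1S,2R,3E,6E,8S,11S,12S,13R,15R)-13-acetoxy-17-(dimethylamino)-11,12-epoxy-8-hydroxycembra-3,6-dien-16,2-olide | CN(C)C[C@@H]1C(=O)O[C@H]2/C=C(\C)C/C=C/[C@@](C)(O)CC[C@@H]3O[C@]3(C)[C@H](OC(C)=O)C[C@@H]12 | intermediate
37 | N-methyl ammonium iodide of 36 | C[N+](C)(C)C[C@@H]1C(=O)O[C@H]2/C=C(\C)C/C=C/[C@@](C)(O)CC[C@@H]3O[C@]3(C)[C@H](OC(C)=O)C[C@@H]12.[I-] | intermediate
38 | (1S,2S,3E,6E,8S,11S,12S,13R)-13-acetoxy-11,12-epoxy-8-hydroxycembra-3,6,15(17)-trien-16,2-olide (CNP0288879.2) | C=C1C(=O)O[C@H]2/C=C(\C)C/C=C/[C@@](C)(O)CC[C@@H]3O[C@]3(C)[C@H](OC(C)=O)C[C@@H]12 | target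

## Step count and least certain steps

Total step count: 21. Longest linear sequence: 21 steps (1 to 38); the sequence is fully linear, with 5, 18, 21, 26 and 27 entering as bought reagents.

**Step 15 (key step).** The most likely failure is poor facial selectivity at C2, because the only control is 1,2-induction from a centre whose two α-substituents are both methylene groups. Oligomerisation of the terminal alkyne, isomerisation of the skipped enyne on zerovalent nickel and direct methyl transfer to the aldehyde are the other threats. The fallback separates bond formation from stereocontrol and sets out from 25 and 26. Zirconium-catalysed carboalumination of 26 (Cp2ZrCl2, AlMe3; then I2) gives (1E)-1-iodo-2-methylpenta-1,4-diene F1. Nozaki–Hiyama–Kishi coupling of F1 with 25 (CrCl2, NiCl2 cat., DMSO) gives 29 together with its C2 epimer, tert-butyl (3S,4S,5E)-4-hydroxy-6-methyl-3-[(2R)-2-[(2S,3S)-2-methyl-3-[(3S)-3-methyl-3-(triethylsilyloxy)pent-4-en-1-yl]oxiran-2-yl]-2-(triethylsilyloxy)ethyl]nona-5,8-dienoate F2. The mixture (or F2 recovered from step 15) is oxidised with Dess–Martin periodinane to the enone tert-butyl (3S,5E)-6-methyl-4-oxo-3-[(2R)-2-[(2S,3S)-2-methyl-3-[(3S)-3-methyl-3-(triethylsilyloxy)pent-4-en-1-yl]oxiran-2-yl]-2-(triethylsilyloxy)ethyl]nona-5,8-dienoate F3. F3 is reduced with (S)-2-methyl-CBS-oxazaborolidine and catecholborane, the alkenyl group acting as the large substituent, and the sequence returns to the route at 29. F3 must be handled without base, since C1 is then α to a ketone and C5 can deconjugate.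

**Step 17.** Ring closure onto the vinyl group flanked by the silylated quaternary C8 may be slow, so that dimers and oligomers formed through the unhindered terminus build up; a Z/E mixture or migration of the skipped diene is also possible. The fallback sets out from 31. Buffered Bu4NF/AcOH removes both silyl groups to give the diol (4S,5R)-4-[(2R)-2-hydroxy-2-[(2R,3S)-3-[(3S)-3-hydroxy-3-methylpent-4-en-1-yl]-2-methyloxiran-2-yl]ethyl]-5-[(1E)-2-methylpenta-1,4-dien-1-yl]oxolan-2-one F4. Its free tertiary allylic hydroxyl is known to speed metathesis at the adjacent vinyl group, and ring closure with the same catalyst gives (1S,2R,3E,6E,8S,11S,12R,13R)-11,12-epoxy-8,13-dihydroxy-17-norcembra-3,6-dien-16,2-olide F5. Resilylation (TESOTf, 2,6-lutidine, −78 °C) returns to the route at 32. F4 must be kept free of acid because of the hydroxyl–oxirane pair.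

**Step 9.** Discrimination between the two monosubstituted alkenes may be incomplete, with hydroboration also at the C8 vinyl group. The fallback sets out from 13. Cross-metathesis with vinylboronic acid pinacol ester (second-generation Hoveyda–Grubbs catalyst), in which the hindered vinyl group should not take part, gives 2-[(1E,4R)-4-[(2S,3S)-2-methyl-3-[(3S)-3-methyl-3-(triethylsilyloxy)pent-4-en-1-yl]oxiran-2-yl]-4-(triethylsilyloxy)but-1-en-1-yl]-4,4,5,5-tetramethyl-1,3,2-dioxaborolane F6. Oxidation of the alkenylboronate (NaBO3·4H2O, THF/H2O) gives the aldehyde 16, and chlorite oxidation (NaClO2, NaH2PO4, 2-methylbut-2-ene) returns to the route at 17.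

**Step 7.** Reagent control may be eroded on the hindered α-quaternary aldehyde, giving both C13 epimers. The fallback sets out from 10. Addition of CH2=CHCH2MgBr gives 12 with its epimer (1S)-1-[(2R,3S)-2-methyl-3-[(3S)-3-methyl-3-(triethylsilyloxy)pent-4-en-1-yl]oxiran-2-yl]but-3-en-1-ol F7. Dess–Martin oxidation of the mixture gives the epoxy ketone 1-[(2S,3S)-2-methyl-3-[(3S)-3-methyl-3-(triethylsilyloxy)pent-4-en-1-yl]oxiran-2-yl]but-3-en-1-one F8. Chelation-controlled reduction with Zn(BH4)2 at low temperature delivers hydride to the zinc-bridged carbonyl–oxirane chelate from the side away from C11 and returns to the route at 12.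

## Further compounds

F1 | step 15 | (1E)-1-iodo-2-methylpenta-1,4-diene | C=CC/C(C)=C/I
F2 | step 15 | tert-butyl (3S,4S,5E)-4-hydroxy-6-methyl-3-[(2R)-2-[(2S,3S)-2-methyl-3-[(3S)-3-methyl-3-(triethylsilyloxy)pent-4-en-1-yl]oxiran-2-yl]-2-(triethylsilyloxy)ethyl]nona-5,8-dienoate (C2 epimer of 29) | C=CC/C(C)=C/[C@@H](O)[C@H](CC(=O)OC(C)(C)C)C[C@@H](O[Si](CC)(CC)CC)[C@@]1(C)O[C@H]1CC[C@](C)(O[Si](CC)(CC)CC)C=C
F3 | step 15 | tert-butyl (3S,5E)-6-methyl-4-oxo-3-[(2R)-2-[(2S,3S)-2-methyl-3-[(3S)-3-methyl-3-(triethylsilyloxy)pent-4-en-1-yl]oxiran-2-yl]-2-(triethylsilyloxy)ethyl]nona-5,8-dienoate | C=CC/C(C)=C/C(=O)[C@H](CC(=O)OC(C)(C)C)C[C@@H](O[Si](CC)(CC)CC)[C@@]1(C)O[C@H]1CC[C@](C)(O[Si](CC)(CC)CC)C=C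
F4 | step 17 | (4S,5R)-4-[(2R)-2-hydroxy-2-[(2R,3S)-3-[(3S)-3-hydroxy-3-methylpent-4-en-1-yl]-2-methyloxiran-2-yl]ethyl]-5-[(1E)-2-methylpenta-1,4-dien-1-yl]oxolan-2-one | C=CC/C(C)=C/[C@@H]1OC(=O)C[C@@H]1C[C@@H](O)[C@@]1(C)O[C@H]1CC[C@](C)(O)C=C
F5 | step 17 | (1S,2R,3E,6E,8S,11S,12R,13R)-11,12-epoxy-8,13-dihydroxy-17-norcembra-3,6-dien-16,2-olide | C1C(=O)O[C@H]2/C=C(\C)C/C=C/[C@@](C)(O)CC[C@@H]3O[C@]3(C)[C@H](O)C[C@@H]12
F6 | step 9 | 2-[(1E,4R)-4-[(2S,3S)-2-methyl-3-[(3S)-3-methyl-3-(triethylsilyloxy)pent-4-en-1-yl]oxiran-2-yl]-4-(triethylsilyloxy)but-1-en-1-yl]-4,4,5,5-tetramethyl-1,3,2-dioxaborolane | CC1(C)OB(/C=C/C[C@@H](O[Si](CC)(CC)CC)[C@@]2(C)O[C@H]2CC[C@](C)(O[Si](CC)(CC)CC)C=C)OC1(C)C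
F7 | step 7 | (1S)-1-[(2R,3S)-2-methyl-3-[(3S)-3-methyl-3-(triethylsilyloxy)pent-4-en-1-yl]oxiran-2-yl]but-3-en-1-ol (C13 epimer of 12) | C=CC[C@H](O)[C@@]1(C)O[C@H]1CC[C@](C)(O[Si](CC)(CC)CC)C=C
F8 | step 7 | 1-[(2S,3S)-2-methyl-3-[(3S)-3-methyl-3-(triethylsilyloxy)pent-4-en-1-yl]oxiran-2-yl]but-3-en-1-one | C=CCC(=O)[C@@]1(C)O[C@H]1CC[C@](C)(O[Si](CC)(CC)CC)C=C
A1 | alternative 1 | 17-membered cyclic allyl propargyl ether (oxygen between C2 and C17; C3≡C4; E C6=C7; 8-OTES; E C11=C12; 13-OTIPS; C1=C15 carrying CH2OTBS, C14 cis to C17) | C1OCC#CC/C=C/[C@@](C)(O[Si](CC)(CC)CC)CC/C=C(\C)[C@H](O[Si](C(C)C)(C(C)C)C(C)C)C/C=C1/CO[Si](C)(C)C(C)(C)C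
A2 | alternative 1 | 14-membered cycloalkynol with C1 and C2 set | C=C(CO[Si](C)(C)C(C)(C)C)[C@H]1[C@@H](O)C#CC/C=C/[C@@](C)(O[Si](CC)(CC)CC)CC/C=C(\C)[C@H](O[Si](C(C)C)(C(C)C)C(C)C)C1
A3 | alternative 2 | seco compound with C5 allylic chloride and (E)-C6 tributylstannyl alkene | CCCC[Sn](CCCC)(CCCC)/C=C/[C@@](C)(O)CC[C@@H]1O[C@]1(C)[C@H](OC(C)=O)C[C@@H](C(=C)CO[Si](C)(C)C(C)(C)C)[C@@H](O[Si](C)(C)C(C)(C)C)/C=C(\C)CCl
A4 | alternative 2 | 14-membered carbocycle with the lactone masked as a bis(tert-butyldimethylsilyl) diol | [C@H]1(O[Si](C)(C)C(C)(C)C)/C=C(\C)C/C=C/[C@@](C)(O)CC[C@@H]2O[C@]2(C)[C@H](OC(C)=O)C[C@H]1C(=C)CO[Si](C)(C)C(C)(C)C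
A5 | alternative 3 | seco ynal with C13 aldehyde and C11≡C12–CH3 alkyne | O=CC[C@@H](C(=C)CO[Si](C)(C)C(C)(C)C)[C@@H](O[Si](C)(C)C(C)(C)C)/C=C(\C)C/C=C/[C@@](C)(O[Si](CC)(CC)CC)CCC#CC
A6 | alternative 3 | 14-membered E allylic triethylsilyl ether | [C@H]1(O[Si](C)(C)C(C)(C)C)/C=C(\C)C/C=C/[C@@](C)(O[Si](CC)(CC)CC)CC/C=C(\C)[C@H](O[Si](CC)(CC)CC)C[C@H]1C(=C)CO[Si](C)(C)C(C)(C)C
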